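## Retrosynthetic overview

1. 22 ⇒ 19 by late changes at ring A and C15 only: desilylation, Mitsunobu inversion at C2, hydride reduction at C2. 19 ⇒ 18 by an SN1′ acetolysis that moves oxygen from C9 to C7 and creates C8=C9. 18 ⇒ enone 7 + side-chain organocerium 16 (bond C9–C11).
2. 7 ⇒ trans-enedione 6 ⇒ cis adduct 5 ⇒ diene 3 + quinone 4 by a catalytic enantioselective Diels–Alder reaction (bonds C1–C10 and C4–C5).
3. Enabling feature, ring B: the oxygen-bearing C6 and the sp2 carbon C9 stand 1,4 to each other, and C9 is flanked by the methyl-bearing C8 and C10. Ring B is therefore a hidden, C2v-symmetric 2,6-dimethyl-1,4-benzoquinone whose C5=C10 edge is a dienophile.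
4. Enabling feature, ring A: the C2 oxygen lies 1,3 to the C4 gem-dimethyl group, so C1–C4 are the silyl dienol ether of mesityl oxide.
5. Ring order: ring B is bought as the quinone, ring A is closed on it in step 2, and no ring is formed afterwards.

Key step: step 2

Remark: labdane numbering is used (ring A = C1–C5 and C10, ring B = C5–C10, side chain C11–C15); β is the face of the C10 methyl group, α the opposite face.

Remark: the (R)-configured catalyst is assumed to expose the face of 4 that leads to the series drawn. If the sense of induction is opposite, the equally available (S)-catalyst is used and nothing else changes.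

## Route

Step 1
Reactants: 1 mesityl oxide
Product: 3 4-methyl-2-(triisopropylsilyloxy)penta-1,3-diene, via lithium dienolate 2 (not isolated)
Conditions: LiN(iPr)2, THF, −78 °C; TIPSOTf, −78 °C → rt
Reagents that add atoms: triisopropylsilyl triflate CC(C)[Si](OS(=O)(=O)C(F)(F)F)(C(C)C)C(C)C
Why: Kinetic deprotonation of the enone at the α′-methyl group followed by O-silylation (silyl dienol ether formation) should give the cross-conjugated 2-silyloxydiene; no stereocentre is formed.

Step 2
Reactants: 3 4-methyl-2-(triisopropylsilyloxy)penta-1,3-diene; 4 2,6-dimethyl-1,4-benzoquinone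
Product: 5 cis-fused Diels–Alder adduct (5β-H and 10β-CH3)
Conditions: 3 (1.5 equiv), (R)-3,3-diphenyl-1-(2-methylphenyl)tetrahydro-1H,3H-pyrrolo[1,2-c][1,3,2]oxazaborole (20 mol %), Tf2NH (18 mol %), CH2Cl2, −78 → −40 °C
Reagents that add atoms: none
Why: The protonated oxazaborolidine binds the more basic and unhindered carbonyl oxygen of 4 (future O6, flanked by two vinylic C–H bonds), and 3 adds in a concerted, asynchronous [4+2] cycloaddition in which its nucleophilic CH2 terminus (C1) bonds ahead to the methyl-bearing β-carbon (C10) while the CMe2 terminus (C4) closes on the α-carbon (C5). The closest known reaction type is the cationic oxazaborolidine-catalysed enantioselective Diels–Alder reaction of 1,4-benzoquinones with 2-silyloxybuta-1,3-dienes, and Lewis acid-promoted Diels–Alder reactions of 4-methyl-2-silyloxypenta-1,3-dienes with hindered cyclic enones show that the terminal gem-dimethyl group is tolerated. Ring A is closed in an intermolecular, suprafacial [4+2] mode by the two σ-bonds C1–C10 and C4–C5 on the C5=C10 edge of ring B, which in one operation delivers 14 of the 20 skeletal carbons, the quaternary C10, the C4 gem-dimethyl group and the masked C2 oxygen. C10 is controlled by the catalyst, whose aryl group covers one face of the bound enone and thereby desymmetrises the achiral quinone, whereas C5 follows from suprafacial addition (H5 cis to the C10 methyl) and is corrected in step 3; endo/exo topology creates no stereocentre because the diene termini are CH2 and CMe2. The step needs regioselectivity, which is secured twice over (the siloxy and terminal methyl groups make C1 the nucleophilic end, catalyst binding at O6 makes C10 the electrophilic end, and the alternative would join CMe2 to a quaternary carbon), and it must stop after one addition, which the hindered C7=C8 bond of 5 ensures.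

Step 3
Reactants: 5 cis-fused Diels–Alder adduct
Product: 6 trans-fused enedione (5α-H and 10β-CH3)
Conditions: DBU (0.2 equiv), toluene, rt
Reagents that add atoms: none
Why: Base-catalysed epimerisation via the C5=C6 dienolate (C5–H is the only acidic C–H because C10 is quaternary, which also blocks aromatisation) should convert the cis adduct into the trans-decalin with 5α-H, the isomer in which neither the quaternary C4 nor C6 has to stand axial on the neighbouring ring.

Step 4
Reactants: 6 trans-fused enedione
Product: 7 6β-hydroxy-7-en-9-one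
Conditions: NaBH4, CeCl3·7H2O, MeOH/CH2Cl2, −78 °C
Reagents that add atoms: none
Why: Luche reduction should add hydride 1,2 to the C6 carbonyl, which is less shielded than the neopentyl C9 carbonyl (next to quaternary C10 and the C8 methyl), and from the α face because the axial methyl groups on C4 and C10 close the β face, which sets the axial 6β-alcohol.

Step 5
Reactants: 8 4-(tert-butyldimethylsilyloxy)but-1-yne
Product: 11 (E)-5-(tert-butyldimethylsilyloxy)-3-methylpent-2-en-1-ol, via alkenylalane 9 (not isolated), via lithium alanate 10 (not isolated)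
Conditions: Me3Al, Cp2ZrCl2 (20 mol %), CH2Cl2, 0 °C → rt; n-BuLi, THF, −78 °C; (CH2O)n, −78 °C → rt; aq. work-up
Reagents that add atoms: trimethylaluminium C[Al](C)C; formaldehyde (from paraformaldehyde) C=O
Why: Negishi carboalumination adds methyl and aluminium syn with aluminium at the terminus, which fixes the E geometry, and the derived alanate is hydroxymethylated with retention of the double-bond geometry.

Step 6
Reactants: 11 (E)-5-(tert-butyldimethylsilyloxy)-3-methylpent-2-en-1-ol
Product: 12 bis-silyl ether
Conditions: TBDPSCl, imidazole, DMF, rt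
Reagents that add atoms: tert-butyldiphenylsilyl chloride CC(C)(C)[Si](Cl)(c1ccccc1)c1ccccc1
Why: Imidazole-promoted silylation of the primary allylic alcohol installs the acid-robust group that has to survive step 11.

Step 7
Reactants: 12 bis-silyl ether
Product: 13 (E)-5-(tert-butyldiphenylsilyloxy)-3-methylpent-3-en-1-ol
Conditions: PPTS (cat.), MeOH, rt
Reagents that add atoms: none
Why: Acid-catalysed methanolysis removes the primary TBS ether much faster than the TBDPS ether (selective desilylation).

Step 8
Reactants: 13 (E)-5-(tert-butyldiphenylsilyloxy)-3-methylpent-3-en-1-ol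
Product: 14 homoallylic iodide
Conditions: I2, PPh3, imidazole, CH2Cl2, 0 °C
Reagents that add atoms: iodine II
Why: Appel-type iodination converts the unhindered primary alcohol by SN2 without touching the trisubstituted alkene.

Step 9
Reactants: 14 homoallylic iodide; 7 6β-hydroxy-7-en-9-one
Product: 17 6β,9β-diol carrying the side chain on the α face of C9, via organolithium 15 (not isolated), via organocerium 16 (not isolated)
Conditions: 14 (2.5 equiv), t-BuLi (5 equiv), Et2O, −78 °C; CeCl3, THF, −78 °C; then 7, −78 → −40 °C; aq. NH4Cl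
Reagents that add atoms: none
Why: Iodine–lithium exchange and transmetalation give a weakly basic organocerium reagent whose 1,2-addition to the hindered C9 enone should occur anti to the axial C10 methyl (α face, 9β-OH), one equivalent being spent on the 6-OH; the C9 stereocentre is erased again in step 11.

Step 10
Reactants: 17 6β,9β-diol
Product: 18 6β-isovalerate of the tertiary allylic alcohol
Conditions: isovaleric anhydride, DMAP, Et3N, CH2Cl2, rt → 40 °C
Reagents that add atoms: isovaleric anhydride CC(C)CC(=O)OC(=O)CC(C)C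
Why: DMAP-catalysed acylation distinguishes the secondary 6β-OH from the tertiary 9-OH, which stays free.

Step 11
Reactants: 18 6β-isovalerate of the tertiary allylic alcohol
Product: 19 7α-acetoxy-6β-isovaleryloxy-15-(tert-butyldiphenylsilyloxy)labda-8,13(E)-dien-2-one
Conditions: AcOH/CH2Cl2, TsOH·H2O (5 mol %), 0 °C → rt
Reagents that add atoms: acetic acid CC(=O)O
Why: Acid-catalysed allylic transposition (SN1′ acetolysis of a tertiary allylic alcohol): ionisation of C9–OH gives the C7–C8–C9 allyl cation, which acetic acid should capture at the less hindered C7 by axial attack on the α face anti to the 6β-acyloxy group (a 6β,7β-acyloxonium ion formed by neighbouring-group participation would be opened at C7 with inversion to the same trans-diaxial diester, as in the Prévost reaction), so that 7α-OAc and the tetrasubstituted C8=C9 bond arise together, while the water released hydrolyses the silyl enol ether to the C2 ketone.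

Step 12
Reactants: 19 7α-acetoxy-6β-isovaleryloxy-15-(tert-butyldiphenylsilyloxy)labda-8,13(E)-dien-2-one
Product: 20 2β-alcohol
Conditions: NaBH4, MeOH/THF, −20 °C
Reagents that add atoms: none
Why: Borohydride reduction of the only ketone, in which hydride reaches C2 from the α face because the syn-axial methyl groups on C4 and C10 block the β face, should give the axial 2β-alcohol and leave the esters untouched.

Step 13
Reactants: 20 2β-alcohol
Product: 21 2α,7α-diacetoxy-6β-isovaleryloxy-15-(tert-butyldiphenylsilyloxy)labda-8,13(E)-diene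
Conditions: AcOH, PPh3, DIAD, toluene, 0 °C → rt
Reagents that add atoms: acetic acid CC(=O)O
Why: Mitsunobu reaction, in which acetate displaces the axial 2β-oxyphosphonium group by SN2 attack from the open α face, inverts C2 and installs the equatorial 2α-acetate in the same operation.

Step 14
Reactants: 21 2α,7α-diacetoxy-6β-isovaleryloxy-15-(tert-butyldiphenylsilyloxy)labda-8,13(E)-diene
Product: 22 2α,7α-diacetoxy-6β-isovaleryloxylabda-8,13(E)-dien-15-ol (CNP0257091.1)
Conditions: HF·pyridine, THF/pyridine, 0 °C → rt
Reagents that add atoms: none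
Why: Fluoride-mediated silyl ether cleavage under mildly acidic conditions should free the C15 allylic alcohol without acyl migration or ester cleavage; no stereocentre is touched.

## Compound list

1 | mesityl oxide (4-methylpent-3-en-2-one) | CC(=O)C=C(C)C | starting material
2 | lithium 4-methylpenta-1,3-dien-2-olate | [Li]OC(=C)C=C(C)C | intermediate
3 | 4-methyl-2-(triisopropylsilyloxy)penta-1,3-diene | C=C(O[Si](C(C)C)(C(C)C)C(C)C)C=C(C)C | intermediate
4 | 2,6-dimethyl-1,4-benzoquinone | CC1=CC(=O)C=C(C)C1=O | starting material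
5 | cis-fused 2,5,5,8a-tetramethyl-7-(triisopropylsilyloxy)-4a,5,8,8a-tetrahydronaphthalene-1,4-dione (5β-H, 10β-CH3) | CC(C)[Si](OC1=CC(C)(C)[C@H]2C(=O)C=C(C)C(=O)[C@@]2(C)C1)(C(C)C)C(C)C | intermediate
6 | trans-fused 2,5,5,8a-tetramethyl-7-(triisopropylsilyloxy)-4a,5,8,8a-tetrahydronaphthalene-1,4-dione (5α-H, 10β-CH3) | CC(C)[Si](OC1=CC(C)(C)[C@@H]2C(=O)C=C(C)C(=O)[C@@]2(C)C1)(C(C)C)C(C)C | intermediate
7 | trans-fused 4-hydroxy-2,5,5,8a-tetramethyl-7-(triisopropylsilyloxy)-4a,5,8,8a-tetrahydronaphthalen-1(4H)-one (5α-H, 6β-OH, 10β-CH3) | CC(C)[Si](OC1=CC(C)(C)[C@@H]2[C@H](O)C=C(C)C(=O)[C@@]2(C)C1)(C(C)C)C(C)C | intermediate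
8 | 4-(tert-butyldimethylsilyloxy)but-1-yne | C#CCCO[Si](C)(C)C(C)(C)C | starting material
9 | (E)-[4-(tert-butyldimethylsilyloxy)-2-methylbut-1-enyl]dimethylalane | C[Al](C)/C=C(\C)CCO[Si](C)(C)C(C)(C)C | intermediate
10 | lithium butyl[(E)-4-(tert-butyldimethylsilyloxy)-2-methylbut-1-enyl]dimethylalanate | [Li+].CCCC[Al-](C)(C)/C=C(\C)CCO[Si](C)(C)C(C)(C)C | intermediate
11 | (E)-5-(tert-butyldimethylsilyloxy)-3-methylpent-2-en-1-ol | CC(C)(C)[Si](C)(C)OCC/C(C)=C/CO | intermediate
12 | (E)-5-(tert-butyldimethylsilyloxy)-1-(tert-butyldiphenylsilyloxy)-3-methylpent-2-ene | CC(C)(C)[Si](C)(C)OCC/C(C)=C/CO[Si](c1ccccc1)(c1ccccc1)C(C)(C)C | intermediate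
13 | (E)-5-(tert-butyldiphenylsilyloxy)-3-methylpent-3-en-1-ol | OCC/C(C)=C/CO[Si](c1ccccc1)(c1ccccc1)C(C)(C)C | intermediate
14 | (E)-tert-butyl[(5-iodo-3-methylpent-2-en-1-yl)oxy]diphenylsilane | ICC/C(C)=C/CO[Si](c1ccccc1)(c1ccccc1)C(C)(C)C | intermediate
15 | (E)-5-(tert-butyldiphenylsilyloxy)-3-methylpent-3-enyllithium | [Li]CC/C(C)=C/CO[Si](c1ccccc1)(c1ccccc1)C(C)(C)C | intermediate
16 | (E)-5-(tert-butyldiphenylsilyloxy)-3-methylpent-3-enylcerium dichloride | Cl[Ce](Cl)CC/C(C)=C/CO[Si](c1ccccc1)(c1ccccc1)C(C)(C)C | intermediate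
17 | 15-(tert-butyldiphenylsilyloxy)-2-(triisopropylsilyloxy)labda-2,7,13(E)-triene-6β,9β-diol, C11 on the α face of C9 | CC(C)[Si](OC1=CC(C)(C)[C@@H]2[C@H](O)C=C(C)[C@@](O)(CC/C(C)=C/CO[Si](c3ccccc3)(c3ccccc3)C(C)(C)C)[C@@]2(C)C1)(C(C)C)C(C)C | intermediate
18 | 6β-isovalerate of 17 (9β-OH free) | CC(C)[Si](OC1=CC(C)(C)[C@@H]2[C@H](OC(=O)CC(C)C)C=C(C)[C@@](O)(CC/C(C)=C/CO[Si](c3ccccc3)(c3ccccc3)C(C)(C)C)[C@@]2(C)C1)(C(C)C)C(C)C | intermediate
19 | 7α-acetoxy-6β-isovaleryloxy-15-(tert-butyldiphenylsilyloxy)labda-8,13(E)-dien-2-one | O=C1CC(C)(C)[C@@H]2[C@H](OC(=O)CC(C)C)[C@@H](OC(C)=O)C(C)=C(CC/C(C)=C/CO[Si](c3ccccc3)(c3ccccc3)C(C)(C)C)[C@@]2(C)C1 | intermediate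
20 | 7α-acetoxy-6β-isovaleryloxy-15-(tert-butyldiphenylsilyloxy)labda-8,13(E)-dien-2β-ol | O[C@@H]1CC(C)(C)[C@@H]2[C@H](OC(=O)CC(C)C)[C@@H](OC(C)=O)C(C)=C(CC/C(C)=C/CO[Si](c3ccccc3)(c3ccccc3)C(C)(C)C)[C@@]2(C)C1 | intermediate
21 | 2α,7α-diacetoxy-6β-isovaleryloxy-15-(tert-butyldiphenylsilyloxy)labda-8,13(E)-diene | CC(=O)O[C@H]1CC(C)(C)[C@@H]2[C@H](OC(=O)CC(C)C)[C@@H](OC(C)=O)C(C)=C(CC/C(C)=C/CO[Si](c3ccccc3)(c3ccccc3)C(C)(C)C)[C@@]2(C)C1 | intermediate
22 | 2α,7α-diacetoxy-6β-isovaleryloxylabda-8,13(E)-dien-15-ol (CNP0257091.1) | CC(=O)O[C@H]1CC(C)(C)[C@@H]2[C@H](OC(=O)CC(C)C)[C@@H](OC(C)=O)C(C)=C(CC/C(C)=C/CO)[C@@]2(C)C1 | target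

## Step count and risks

Total step count: 14. Longest linear sequence: 10 steps (steps 1–4 and 9–14, or equally steps 5–14).

**Step 2.**
- What may go wrong: the cycloaddition may be slow because the diene reaches its s-cis form only against the inside methyl group. The strong acid may protodesilylate the diene. Facial selectivity may erode with this bulkier diene.
- Fallback: it sets out from 3 and 4 and changes the source of absolute configuration.
- The cycloaddition is run racemically with stoichiometric BF3·OEt2 in CH2Cl2 at low temperature. This acid also binds the unhindered carbonyl oxygen and therefore keeps the regiochemistry. It gives 5 together with its mirror image, the ent-cis adduct F1.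
- DBU as in step 3 gives 6 together with the ent-trans-enedione F2.
- The enantiomers are then parted by kinetic resolution in an oxazaborolidine-catalysed borane reduction (CBS reduction, B-methyl oxazaborolidine, BH3·SMe2). The catalyst antipode is chosen so that its preferred hydride delivery matches the open α face of 6. Then 6 is reduced quickly at C6 and F2 is left behind.
- The fallback comes back to the route at 7.

**Step 3.**
- What may go wrong: the base-mediated equilibrium may stop short of the trans isomer. Ring B of the enedione has four sp2 carbons and offers no syn-axial partners, so a cis form with C4 axial on ring B is penalised only weakly.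
- Fallback: it sets out from 5 and moves the epimerisation to a later compound in which C9 is a fully substituted sp3 carbon.
- Luche reduction of 5 at C6 gives the cis-fused allylic alcohol F3 (C6 epimers, inconsequential).
- Organocerium 16 adds to C9 from the convex β face to give the cis-fused diol F4.
- MnO2 in CH2Cl2 re-oxidises only the secondary allylic alcohol to the cis-fused 9α-hydroxy-7-en-6-one F5.
- DBU then epimerises C5. The cis form with C4 axial on ring B now suffers a syn-axial contact with the 9α-OH, and this should give the trans-fused 9α-hydroxy-7-en-6-one F6, the substitution pattern of natural 9-hydroxylabd-7-en-6-ones.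
- Luche reduction from the α face gives the 6β,9α-diol F7, and isovalerylation as in step 10 gives the 6β-isovalerate F8.
- Because step 11 ionises C9, F8 gives the same allyl cation as 18. The fallback comes back to the route at 19.

**Step 11.**
- What may go wrong: the allyl cation may lose a proton from C11 or the C8 methyl to give dienes instead of being captured. Acetate may also be captured with poor facial selectivity, or the allylic silyl ether at C15 may solvolyse.
- Fallback: it sets out from 18 and replaces ionisation by two stereospecific events.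
- A 1,3-transposition catalysed by Ph3SiOReO3 (Et2O, −50 → 0 °C) proceeds suprafacially through the perrhenate ester. It should give the 7β-alcohol F9 with the C8=C9 bond in place and the silyl enol ether intact.
- A Mitsunobu reaction (AcOH, PPh3, DIAD) inverts C7 to the 7α-acetate silyl enol ether F10.
- Aqueous oxalic acid in THF then cleaves the enol ether. The fallback comes back to the route at 19.

Further compounds
F1 | step 2 | ent-cis adduct (mirror image of 5) | CC(C)[Si](OC1=CC(C)(C)[C@@H]2C(=O)C=C(C)C(=O)[C@]2(C)C1)(C(C)C)C(C)C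
F2 | step 2 | ent-trans-enedione (mirror image of 6) | CC(C)[Si](OC1=CC(C)(C)[C@H]2C(=O)C=C(C)C(=O)[C@]2(C)C1)(C(C)C)C(C)C
F3 | step 3 | cis-fused 6-hydroxy-7-en-9-one (5β-H, C6 epimers) | CC(C)[Si](OC1=CC(C)(C)[C@H]2C(O)C=C(C)C(=O)[C@@]2(C)C1)(C(C)C)C(C)C
F4 | step 3 | cis-fused 6,9α-diol with the side chain on the β face of C9 (5β-H, C6 epimers) | CC(C)[Si](OC1=CC(C)(C)[C@H]2C(O)C=C(C)[C@](O)(CC/C(C)=C/CO[Si](c3ccccc3)(c3ccccc3)C(C)(C)C)[C@@]2(C)C1)(C(C)C)C(C)C
F5 | step 3 | cis-fused 9α-hydroxy-7-en-6-one (5β-H) | CC(C)[Si](OC1=CC(C)(C)[C@H]2C(=O)C=C(C)[C@](O)(CC/C(C)=C/CO[Si](c3ccccc3)(c3ccccc3)C(C)(C)C)[C@@]2(C)C1)(C(C)C)C(C)C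
F6 | step 3 | trans-fused 9α-hydroxy-7-en-6-one (5α-H) | CC(C)[Si](OC1=CC(C)(C)[C@@H]2C(=O)C=C(C)[C@](O)(CC/C(C)=C/CO[Si](c3ccccc3)(c3ccccc3)C(C)(C)C)[C@@]2(C)C1)(C(C)C)C(C)C
F7 | step 3 | trans-fused 6β,9α-diol (C9 epimer of 17) | CC(C)[Si](OC1=CC(C)(C)[C@@H]2[C@H](O)C=C(C)[C@](O)(CC/C(C)=C/CO[Si](c3ccccc3)(c3ccccc3)C(C)(C)C)[C@@]2(C)C1)(C(C)C)C(C)C
F8 | step 3 | 6β-isovalerate of F7 (C9 epimer of 18) | CC(C)[Si](OC1=CC(C)(C)[C@@H]2[C@H](OC(=O)CC(C)C)C=C(C)[C@](O)(CC/C(C)=C/CO[Si](c3ccccc3)(c3ccccc3)C(C)(C)C)[C@@]2(C)C1)(C(C)C)C(C)C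
F9 | step 11 | 6β-isovaleryloxy-15-(tert-butyldiphenylsilyloxy)-2-(triisopropylsilyloxy)labda-2,8,13(E)-trien-7β-ol | CC(C)[Si](OC1=CC(C)(C)[C@@H]2[C@H](OC(=O)CC(C)C)[C@H](O)C(C)=C(CC/C(C)=C/CO[Si](c3ccccc3)(c3ccccc3)C(C)(C)C)[C@@]2(C)C1)(C(C)C)C(C)C
F10 | step 11 | 7α-acetoxy-6β-isovaleryloxy-15-(tert-butyldiphenylsilyloxy)-2-(triisopropylsilyloxy)labda-2,8,13(E)-triene | CC(C)[Si](OC1=CC(C)(C)[C@@H]2[C@H](OC(=O)CC(C)C)[C@@H](OC(C)=O)C(C)=C(CC/C(C)=C/CO[Si](c3ccccc3)(c3ccccc3)C(C)(C)C)[C@@]2(C)C1)(C(C)C)C(C)C
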